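Terpenoid carbons are named by cadinane numbering: ring A = C1, C6–C10 (C7 carries isopropyl, C10 methyl), ring B = C1–C6 (C5=C6 alkene, C4 = spiro carbon), C15 = the CH2 of pyran ring C, ring D = the arene.
Ring C is opened last by a retro-hetero-Diels–Alder (O–C4 and C15–CHPh bonds) to an o-quinone methide (from 2,4,6-trihydroxyisophthalaldehyde and benzaldehyde) and a bicyclic diene with an exocyclic C4=C15 methylene; C15 is then removed (retro-Wittig) to the ring B enone C6=C5–C4=O.
Key disconnection: ring B of that enone is cut at C5=C6 and at C3–C4, giving a 6-(2-iodoethyl) derivative of (−)-menthone (ring A with C7, C10 and C1 in place; C6 = its carbonyl carbon, C3 = the CH2I carbon) and a two-carbon phosphonoacetyl unit (C4, C5); forward this is a one-flask Fukuyama acylation / intramolecular Horner–Wadsworth–Emmons annulation.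
Enabling feature: the ring B alkene C5=C6 is exocyclic to ring A at the ring-fusion carbon C6 and lies 1,3 to the oxygen-bearing spiro carbon C4, so C6=C5–C4(O) is an enone retron whose β-carbon is the carbonyl carbon of menthone and whose C3–C4 bond ends in an unbranched CH2.
Ring order: A (chiral pool; C1 set cis to the C10 methyl by kinetic protonation after iodide opening of a spiro-cyclopropyl ketone) → B (key step) → C, fused onto the preformed arene D in the last step, which also sets C4 and the benzylic centre.

Key step: step 5

Remark: 2,4,6-trihydroxybenzene-1,3-dicarbaldehyde and 2-(diethoxyphosphoryl)acetic acid are taken as purchasable; quinone methide 17 is drawn without alkene geometry because it reacts through the s-cis heterodiene that carries phenyl on the outside.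

Step 1
Reactants: 1 (−)-menthone
Product: 5 (3R,6S)-3-methyl-2-methylidene-6-(propan-2-yl)cyclohexan-1-one, via lithium enolate 2 (not isolated), via Mannich base 3 (not isolated), via ammonium iodide 4 (not isolated)
Conditions: LDA, THF, −78 °C; Me2N=CH2+ I−, −78 °C → rt; MeI, rt; aq NaHCO3, CH2Cl2, rt
Reagents that add atoms: Eschenmoser's salt (N,N-dimethylmethylideneammonium iodide), C=[N+](C)C.[I-]; iodomethane, CI (its methyl stays only in intermediate 4); lithium diisopropylamide, [Li]N(C(C)C)C(C)C (lithium stays only in intermediate 2)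
Why: Eschenmoser α-methylenation: LDA at −78 °C removes the less hindered CH2 proton (kinetic enolate, the isopropyl-bearing centre is untouched), the enolate is aminomethylated (Mannich reaction), and N-methylation followed by mild-base E1cB loss of trimethylamine gives the exocyclic methylene, which can only form at this α-carbon because the other one carries a single hydrogen; no stereocentre is created.

Step 2
Reactants: 5 (3R,6S)-3-methyl-2-methylidene-6-(propan-2-yl)cyclohexan-1-one
Product: 6 (5S,8R)-8-methyl-5-(propan-2-yl)spiro[2.5]octan-4-one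
Conditions: Me3S(O)I, NaH, DMSO, rt; then 5, rt
Reagents that add atoms: trimethylsulfoxonium iodide, C[S+](C)(C)=O.[I-] (one CH2)
Why: Corey–Chaykovsky cyclopropanation: the soft sulfoxonium ylide adds 1,4 to the unhindered exocyclic enone and the enolate displaces dimethyl sulfoxide in a 3-exo-tet closure; the spiro carbon carries two identical CH2 arms, so no stereocentre is created, and the weakly basic ylide should leave the α-isopropyl centre intact.

Step 3
Reactants: 6 (5S,8R)-8-methyl-5-(propan-2-yl)spiro[2.5]octan-4-one
Product: 8 (2R,3R,6S)-2-(2-iodoethyl)-3-methyl-6-(propan-2-yl)cyclohexan-1-one, via silyl enol ether 7 (not isolated)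
Conditions: Me3SiI (1.1 equiv), CH2Cl2, −78 → −20 °C; then MeOH, −78 °C; aq NaHCO3 at −78 °C
Reagents that add atoms: iodotrimethylsilane, C[Si](C)(C)I (iodine stays in 8; the silyl group stays only in intermediate 7)
Why: Homoconjugate (1,5-) opening of the cyclopropyl ketone by iodotrimethylsilane (O-silylation, iodide attack at a cyclopropane CH2) gives the regiodefined silyl enol ether 7, and its kinetic C-protonation sets C1: A(1,2) strain holds the neighbouring C10 methyl pseudo-axial, so the proton should enter axially on the opposite face and leave the iodoethyl chain cis to the methyl group (2R), the less stable but required arrangement.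

Step 4
Reactants: 9 2-(diethoxyphosphoryl)acetic acid
Product: 10 S-ethyl 2-(diethoxyphosphoryl)ethanethioate
Conditions: EtSH, DCC, DMAP (cat.), CH2Cl2, 0 °C → rt
Reagents that add atoms: ethanethiol, CCS
Why: Steglich-type thioesterification (carbodiimide activation of the acid, DMAP acyl transfer to the thiol) provides the acyl donor for the Fukuyama coupling; no stereocentre is involved.

Step 5
Reactants: 8 (2R,3R,6S)-2-(2-iodoethyl)-3-methyl-6-(propan-2-yl)cyclohexan-1-one; 10 S-ethyl 2-(diethoxyphosphoryl)ethanethioate
Product: 13 (4aR,5R,8S)-5-methyl-8-(propan-2-yl)-4,4a,5,6,7,8-hexahydronaphthalen-2(3H)-one, via alkylzinc iodide 11 (not isolated), via keto phosphonate 12 (not isolated)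
Conditions: Zn dust (activated with BrCH2CH2Br, Me3SiCl), THF, 35 °C; then 10, PdCl2(PPh3)2 (5 mol %), toluene, rt; then LiCl, DBU, MeCN, rt → 50 °C (one flask)
Reagents that add atoms: zinc, [Zn] (stays only in intermediate 11)
Why: Zinc inserts into the primary C–I bond to give the γ-keto alkylzinc iodide 11, which neither adds to nor enolises the ring ketone; zerovalent palladium (formed from the divalent precatalyst) inserts into the acyl–S bond of 10, transmetalates with 11 and reductively eliminates to form C3–C4 (Fukuyama thioester–organozinc ketone synthesis), giving β-keto phosphonate 12. LiCl/DBU then removes only the doubly activated C5–H (roughly eight pKa units more acidic than the ring ketone α-hydrogens), and the chelated phosphonate carbanion adds to the ring A carbonyl C6 and expels diethyl phosphate through the oxaphosphetane to form C5=C6 (intramolecular Horner–Wadsworth–Emmons reaction under Masamune–Roush conditions; the closest known type is the β-keto phosphonate cyclohexenone annulation onto α-substituted cyclohexanones). Ring B closes by a 6-(enolendo)-exo-trig addition of C5 to the C6 carbonyl followed by syn-elimination, so the alkene position is fixed by the phosphonate and cannot move into ring A as it could in an aldol dehydration. No stereocentre is created; what the step must do is conserve the kinetically set, epimerisable C1 (and C7) next to the ketone, which the non-basic zinc/palladium stage and the weak amine base should secure. The chemoselectivity needed (acyl transfer without attack on the ring ketone, olefination without ketone enolisation) rests on the low basicity of the alkylzinc iodide and on the acidity gap within 12.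

Step 6
Reactants: 13 (4aR,5R,8S)-5-methyl-8-(propan-2-yl)-4,4a,5,6,7,8-hexahydronaphthalen-2(3H)-one
Product: 14 (1S,4R,4aR)-4-methyl-7-methylidene-1-(propan-2-yl)-1,2,3,4,4a,5,6,7-octahydronaphthalene
Conditions: Ph3PCH3Br, NaHMDS (slight deficit), THF, 0 °C; then 13, 0 °C → rt
Reagents that add atoms: methyltriphenylphosphonium bromide, C[P+](c1ccccc1)(c1ccccc1)c1ccccc1.[Br-] (one CH2)
Why: Wittig methylenation of the unhindered enone carbonyl (1,2-addition of the unstabilised ylide, oxaphosphetane collapse) should give the s-trans-locked exocyclic diene; the deficit of base keeps the γ-stereocentres C1 and C7 from dienolate formation, and no stereocentre is created.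

Step 7
Reactants: 14 (1S,4R,4aR)-4-methyl-7-methylidene-1-(propan-2-yl)-1,2,3,4,4a,5,6,7-octahydronaphthalene; 15 2,4,6-trihydroxybenzene-1,3-dicarbaldehyde; 16 benzaldehyde
Product: 18 guajadial C, via o-quinone methide 17 (not isolated)
Conditions: H2O (on-water suspension), 100 °C, sealed tube
Reagents that add atoms: none
Why: Knoevenagel condensation of benzaldehyde at the free ring CH of 15 gives o-quinone methide 17, which should undergo an inverse-electron-demand hetero-Diels–Alder reaction (a biomimetic reaction type established for quinone methides of this phloroglucinol with terpene alkenes) at the 1,1-disubstituted exocyclic alkene of 14 with oxygen bonding to the more substituted C4; the spiro centre (S) is expected from axial C–O bond formation on the ring B sofa (face syn to C10, anti to the axial C3–H), and the benzylic centre (R) from the endo orientation of the C5=C6 vinyl group, which places phenyl cis to C5.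

Compound list
1 | (−)-menthone, (2S,5R)-5-methyl-2-(propan-2-yl)cyclohexan-1-one | CC(C)[C@@H]1CC[C@@H](C)CC1=O | starting material
2 | lithium (3R,6S)-3-methyl-6-(propan-2-yl)cyclohex-1-en-1-olate | CC(C)[C@@H]1CC[C@@H](C)C=C1O[Li] | intermediate
3 | (3R,6S)-2-[(dimethylamino)methyl]-3-methyl-6-(propan-2-yl)cyclohexan-1-one (C2 epimers) | CC(C)[C@@H]1CC[C@@H](C)C(CN(C)C)C1=O | intermediate
4 | N,N,N-trimethyl-1-[(2R,5S)-2-methyl-6-oxo-5-(propan-2-yl)cyclohexyl]methanaminium iodide (C1 epimers) | CC(C)[C@@H]1CC[C@@H](C)C(C[N+](C)(C)C)C1=O.[I-] | intermediate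
5 | (3R,6S)-3-methyl-2-methylidene-6-(propan-2-yl)cyclohexan-1-one | CC(C)[C@@H]1CC[C@@H](C)C(=C)C1=O | intermediate
6 | (5S,8R)-8-methyl-5-(propan-2-yl)spiro[2.5]octan-4-one | CC(C)[C@@H]1CC[C@@H](C)C2(CC2)C1=O | intermediate
7 | {[(3R,6S)-2-(2-iodoethyl)-3-methyl-6-(propan-2-yl)cyclohex-1-en-1-yl]oxy}trimethylsilane | CC(C)[C@@H]1CC[C@@H](C)C(CCI)=C1O[Si](C)(C)C | intermediate
8 | (2R,3R,6S)-2-(2-iodoethyl)-3-methyl-6-(propan-2-yl)cyclohexan-1-one | CC(C)[C@@H]1CC[C@@H](C)[C@@H](CCI)C1=O | intermediate
9 | 2-(diethoxyphosphoryl)acetic acid | OC(=O)CP(=O)(OCC)OCC | starting material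
10 | S-ethyl 2-(diethoxyphosphoryl)ethanethioate | CCSC(=O)CP(=O)(OCC)OCC | intermediate
11 | {2-[(1R,2R,5S)-2-methyl-6-oxo-5-(propan-2-yl)cyclohexyl]ethyl}zinc iodide | CC(C)[C@@H]1CC[C@@H](C)[C@@H](CC[Zn]I)C1=O | intermediate
12 | diethyl {2-oxo-4-[(1R,2R,5S)-2-methyl-6-oxo-5-(propan-2-yl)cyclohexyl]butyl}phosphonate | CC(C)[C@@H]1CC[C@@H](C)[C@@H](CCC(=O)CP(=O)(OCC)OCC)C1=O | intermediate
13 | (4aR,5R,8S)-5-methyl-8-(propan-2-yl)-4,4a,5,6,7,8-hexahydronaphthalen-2(3H)-one | CC(C)[C@@H]1CC[C@@H](C)[C@H]2CCC(=O)C=C12 | intermediate
14 | (1S,4R,4aR)-4-methyl-7-methylidene-1-(propan-2-yl)-1,2,3,4,4a,5,6,7-octahydronaphthalene | CC(C)[C@@H]1CC[C@@H](C)[C@H]2CCC(=C)C=C12 | intermediate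
15 | 2,4,6-trihydroxybenzene-1,3-dicarbaldehyde (2,4-diformylphloroglucinol) | O=Cc1c(O)cc(O)c(C=O)c1O | starting material
16 | benzaldehyde | O=Cc1ccccc1 | starting material
17 | 5-benzylidene-2,4-dihydroxy-6-oxocyclohexa-1,3-diene-1,3-dicarbaldehyde (o-quinone methide) | O=C1C(=Cc2ccccc2)C(O)=C(C=O)C(O)=C1C=O | intermediate
18 | guajadial C, (2S,4R,4a'R,5'R,8'S)-5,7-dihydroxy-5'-methyl-4-phenyl-8'-(propan-2-yl)-3,3',4,4',4a',5',6',7'-octahydro-8'H-spiro[chromene-2,2'-naphthalene]-6,8-dicarbaldehyde | CC(C)[C@@H]1CC[C@@H](C)[C@H]2CC[C@@]3(C=C12)C[C@H](c1ccccc1)c1c(O)c(C=O)c(O)c(C=O)c1O3 | target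

Total step count: 7. Longest linear sequence: 6 steps (steps 1, 2, 3, 5, 6, 7); step 4 is a one-step side branch.

Steps most likely to fail

Step 7. The cycloaddition may discriminate poorly between the two faces of the remote exocyclic alkene or between endo and exo approach, and the diene may isomerise or the quinone methide oligomerise before capture. The fallback sets out from enone 13 and returns at 18. Cerium-mediated 1,2-addition of (E)-2-phenylethenyllithium (from (E)-β-bromostyrene and t-BuLi; CeCl3, THF, −78 °C) should give the tertiary bis-allylic alcohol (4aR,5R,8S)-5-methyl-2-[(E)-2-phenylethenyl]-8-(propan-2-yl)-2,3,4,4a,5,6,7,8-octahydronaphthalen-2-ol F1 (either C2 epimer serves). Camphorsulfonic acid in CH2Cl2 at 0 °C in the presence of 15 should ionise it to a pentadienyl cation, which the free ring carbon of 15 attacks at the benzylic terminus (Friedel–Crafts alkylation); the neighbouring phenol then closes ring C at the tertiary allylic C4 (cycloetherification). This is a stepwise [3+3] chroman annulation of the phenol–allylic alcohol type, and because the C–O bond forms reversibly under acid the spiro centre can be equilibrated.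

Step 5. The organozinc may be protonated by the acidic thioester, or closure onto the doubly α-branched ketone may stall so that prolonged base exposure erodes C1. The fallback runs from 8 to 13. Zinc reagent 11 is made as in the route and cross-coupled with vinyl bromide (Pd(PPh3)4, THF; Negishi coupling) to give (2R,3R,6S)-2-(but-3-en-1-yl)-3-methyl-6-(propan-2-yl)cyclohexan-1-one F2. Tsuji–Wacker oxidation (PdCl2, CuCl, O2, DMF–H2O) should give the 1,5-diketone (2R,3R,6S)-3-methyl-2-(3-oxobutyl)-6-(propan-2-yl)cyclohexan-1-one F3. Pyrrolidine/AcOH (enamine of the unhindered methyl ketone, intramolecular aldol condensation) then closes ring B to 13.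

Step 3. Protonation of the silyl enol ether from the wrong face, or enolisation by adventitious HI after protonation, would erode the 2,3-cis relationship; a free enolate would also re-close to the cyclopropane. The fallback runs from 5 to 8 and avoids both acid and a γ-leaving group at the protonation stage. Copper-catalysed conjugate addition of {[dimethyl(propan-2-yloxy)silyl]methyl}magnesium chloride (CuBr·SMe2, Me3SiCl, THF, −78 °C; a hydroxymethyl anion equivalent) should give trimethyl{[(3R,6S)-2-{2-[dimethyl(propan-2-yloxy)silyl]ethyl}-3-methyl-6-(propan-2-yl)cyclohex-1-en-1-yl]oxy}silane F4. Fluoride-triggered, buffered protonation (Bu4NF, AcOH, THF, −78 °C) should give the cis ketone (2R,3R,6S)-2-{2-[dimethyl(propan-2-yloxy)silyl]ethyl}-3-methyl-6-(propan-2-yl)cyclohexan-1-one F5. Tamao oxidation (KF, KHCO3, H2O2, THF–MeOH) gives (2R,3R,6S)-2-(2-hydroxyethyl)-3-methyl-6-(propan-2-yl)cyclohexan-1-one F6, and Appel-type iodination (I2, PPh3, imidazole, CH2Cl2) returns 8.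

Further compounds
F1 | step 7 | (4aR,5R,8S)-5-methyl-2-[(E)-2-phenylethenyl]-8-(propan-2-yl)-2,3,4,4a,5,6,7,8-octahydronaphthalen-2-ol (C2 epimers) | CC(C)[C@@H]1CC[C@@H](C)[C@H]2CCC(O)(/C=C/c3ccccc3)C=C12
F2 | step 5 | (2R,3R,6S)-2-(but-3-en-1-yl)-3-methyl-6-(propan-2-yl)cyclohexan-1-one | CC(C)[C@@H]1CC[C@@H](C)[C@@H](CCC=C)C1=O
F3 | step 5 | (2R,3R,6S)-3-methyl-2-(3-oxobutyl)-6-(propan-2-yl)cyclohexan-1-one | CC(C)[C@@H]1CC[C@@H](C)[C@@H](CCC(C)=O)C1=O
F4 | step 3 | trimethyl{[(3R,6S)-2-{2-[dimethyl(propan-2-yloxy)silyl]ethyl}-3-methyl-6-(propan-2-yl)cyclohex-1-en-1-yl]oxy}silane | CC(C)[C@@H]1CC[C@@H](C)C(CC[Si](C)(C)OC(C)C)=C1O[Si](C)(C)C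
F5 | step 3 | (2R,3R,6S)-2-{2-[dimethyl(propan-2-yloxy)silyl]ethyl}-3-methyl-6-(propan-2-yl)cyclohexan-1-one | CC(C)[C@@H]1CC[C@@H](C)[C@@H](CC[Si](C)(C)OC(C)C)C1=O
F6 | step 3 | (2R,3R,6S)-2-(2-hydroxyethyl)-3-methyl-6-(propan-2-yl)cyclohexan-1-one | CC(C)[C@@H]1CC[C@@H](C)[C@@H](CCO)C1=O
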